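## Retrosynthetic overview

1. Target 10 comes from tribenzyl ether 9 by global O-debenzylation; ring A is the aromatic butanoylphloroglucinol ring, ring B the dimethylcyclohexadienone (filicinic acid) ring.
2. Key disconnection of 9 is the ArC–CH2 bond: aryl bromide 4 (electrophile) plus the boron homoenolate 8 of ring B (ring B–CH2–BF3K, nucleophilic β-carbon), joined by palladium catalysis.
3. 8 comes from acetylfilicinic acid 7 and BrCH2BF3K; 7 comes from dearomatising gem-dimethylation of 2,4,6-trihydroxyacetophenone 5.
4. 4 comes from phloroglucinol 1 by Friedel–Crafts butanoylation, O-benzylation and ring bromination.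
5. No ring is formed by cyclisation: ring A is carried through from 1, and ring B is obtained by dearomatising the bought aromatic ring of 5 before the two rings are joined.

Assumption: the target has no stereocentre and no stereogenic double bond, so it is achiral and "single enantiomer" means the single constitution (enol tautomer) drawn.

## Route

Step 1
Reactants: 1 phloroglucinol (benzene-1,3,5-triol)
Product: 2 1-(2,4,6-trihydroxyphenyl)butan-1-one
Conditions: butanoyl chloride (1.05 equiv), AlCl3 (3.5 equiv), PhNO2/CH2Cl2, 0 °C to 45 °C; then 1 M HCl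
Reagents that add atoms: butanoyl chloride, CCCC(=O)Cl
Why: Friedel–Crafts C-acylation of the very electron-rich triol stops at the mono-ketone because the first acyl group, chelated to AlCl3, deactivates the ring.

Step 2
Reactants: 2 1-(2,4,6-trihydroxyphenyl)butan-1-one
Product: 3 1-[2,4,6-tris(benzyloxy)phenyl]butan-1-one
Conditions: BnBr (3.6 equiv), K2CO3 (4 equiv), DMF, 60 °C
Reagents that add atoms: benzyl bromide, BrCc1ccccc1
Why: Williamson O-benzylation with a carbonate base in a dipolar aprotic solvent favours O- over C-alkylation, and capping all three phenols prevents bromonium transfer and phenoxide-driven retro-Michael scrambling of the methylene bridge in step 6.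

Step 3
Reactants: 3 1-[2,4,6-tris(benzyloxy)phenyl]butan-1-one
Product: 4 1-[2,4,6-tris(benzyloxy)-3-bromophenyl]butan-1-one
Conditions: NBS (1.05 equiv), MeCN, 0 °C to rt, dark
Reagents that add atoms: N-bromosuccinimide, O=C1CCC(=O)N1Br
Why: Electrophilic aromatic bromination at one of the two equivalent, doubly alkoxy-activated ring positions; one equivalent at low temperature in the dark avoids dibromination and side-chain bromination.

Step 4
Reactants: 5 2,4,6-trihydroxyacetophenone
Product: 7 2-acetyl-3,5-dihydroxy-4,4-dimethylcyclohexa-2,5-dien-1-one (acetylfilicinic acid), via 2,4,6-trihydroxy-3-methylacetophenone 6 (not isolated)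
Conditions: NaOMe (3.2 equiv), MeI (2.2 equiv), MeOH, 0 °C to rt; then 1 M HCl
Reagents that add atoms: iodomethane, CI
Why: Dearomatising double C-methylation of the phloroglucinol polyanion, in which the second methyl group enters at the already methylated carbon of 6 and locks ring B as the non-aromatic trione; the yield is moderate because of other C-methylated by-products, and no stereocentre is formed.

Step 5
Reactants: 7 2-acetyl-3,5-dihydroxy-4,4-dimethylcyclohexa-2,5-dien-1-one
Product: 8 potassium [(5-acetyl-2,4-dihydroxy-3,3-dimethyl-6-oxocyclohexa-1,4-dien-1-yl)methyl]trifluoroborate (ring B–CH2–BF3K, the boron homoenolate of ring B)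
Conditions: BrCH2BF3K (1.05 equiv), K2CO3 (1.5 equiv), acetone/H2O 4:1, 55 °C; then AcOH to pH 5, salt extracted into hot acetone and precipitated with Et2O
Reagents that add atoms: potassium (bromomethyl)trifluoroborate, [K+].F[B-](F)(F)CBr
Why: Proposed new method: SN2 C-alkylation of the soft C6 enolate carbon (the only ring CH, between C1=O and the C5 enolate oxygen) by the bromomethyl carbon gives the β-boryl ketone, and the anionic BF3 group then disfavours a second alkylation at C6 electrostatically; the closest known reaction types are bromide displacement from potassium halomethyltrifluoroborates by alkoxides, amines and carbanions, and the C6-methylation or C6-prenylation of acylfilicinic acids.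

Step 6
Reactants: 4 1-[2,4,6-tris(benzyloxy)-3-bromophenyl]butan-1-one; 8 potassium [(5-acetyl-2,4-dihydroxy-3,3-dimethyl-6-oxocyclohexa-1,4-dien-1-yl)methyl]trifluoroborate (1.3 equiv)
Product: 9 2-acetyl-6-{[2,4,6-tris(benzyloxy)-3-butanoylphenyl]methyl}-3,5-dihydroxy-4,4-dimethylcyclohexa-2,5-dien-1-one
Conditions: Pd(OAc)2 (5 mol %), RuPhos (2-dicyclohexylphosphino-2',6'-diisopropoxybiphenyl, 10 mol %), K2CO3 (5 equiv), toluene/H2O 4:1, degassed, 85 °C; then 1 M HCl to pH 3
Reagents that add atoms: none
Why: Suzuki–Miyaura B-alkyl cross-coupling of a potassium β-trifluoroborato ketone, a known reaction type for simple homoenolate trifluoroborates that is here stretched to a free enolised trione: the exocyclic carbon, which would be the electrophilic Michael terminus of a 6-methylene trione, is delivered as a nucleophile from boron to the arylpalladium bromide formed at the electrophilic C–Br carbon of 4, the bulky electron-rich biaryl phosphine copes with the di-ortho-alkoxy bromide, the enolised sp2 C6 offers no β-hydrogen for elimination, and no stereocentre is created.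

Step 7
Reactants: 9 2-acetyl-6-{[2,4,6-tris(benzyloxy)-3-butanoylphenyl]methyl}-3,5-dihydroxy-4,4-dimethylcyclohexa-2,5-dien-1-one
Product: 10 2-acetyl-6-[(3-butanoyl-2,4,6-trihydroxyphenyl)methyl]-3,5-dihydroxy-4,4-dimethylcyclohexa-2,5-dien-1-one (target)
Conditions: H2 (1 atm), 10% Pd/C, EtOAc/MeOH 1:1, rt
Reagents that add atoms: none
Why: Catalytic hydrogenolysis of the three benzyl aryl ethers under neutral conditions leaves the hydrogen-bonded aryl ketone and the tetrasubstituted enol double bonds alone and avoids both base-induced scrambling and acid-induced xanthene cyclisation of the methylene-bridged dimer.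

## Compound list

1 | phloroglucinol (benzene-1,3,5-triol) | Oc1cc(O)cc(O)c1 | starting material
2 | 1-(2,4,6-trihydroxyphenyl)butan-1-one | CCCC(=O)c1c(O)cc(O)cc1O | intermediate
3 | 1-[2,4,6-tris(benzyloxy)phenyl]butan-1-one | CCCC(=O)c1c(OCc2ccccc2)cc(OCc2ccccc2)cc1OCc1ccccc1 | intermediate
4 | 1-[2,4,6-tris(benzyloxy)-3-bromophenyl]butan-1-one | CCCC(=O)c1c(OCc2ccccc2)cc(OCc2ccccc2)c(Br)c1OCc1ccccc1 | intermediate
5 | 2,4,6-trihydroxyacetophenone | CC(=O)c1c(O)cc(O)cc1O | starting material
6 | 2,4,6-trihydroxy-3-methylacetophenone | CC(=O)c1c(O)cc(O)c(C)c1O | intermediate (not isolated)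
7 | 2-acetyl-3,5-dihydroxy-4,4-dimethylcyclohexa-2,5-dien-1-one (acetylfilicinic acid) | CC(=O)C1=C(O)C(C)(C)C(O)=CC1=O | intermediate
8 | potassium [(5-acetyl-2,4-dihydroxy-3,3-dimethyl-6-oxocyclohexa-1,4-dien-1-yl)methyl]trifluoroborate | CC(=O)C1=C(O)C(C)(C)C(O)=C(C[B-](F)(F)F)C1=O.[K+] | intermediate
9 | 2-acetyl-6-{[2,4,6-tris(benzyloxy)-3-butanoylphenyl]methyl}-3,5-dihydroxy-4,4-dimethylcyclohexa-2,5-dien-1-one | CCCC(=O)c1c(OCc2ccccc2)cc(OCc2ccccc2)c(CC2=C(O)C(C)(C)C(O)=C(C(C)=O)C2=O)c1OCc1ccccc1 | intermediate
10 | 2-acetyl-6-[(3-butanoyl-2,4,6-trihydroxyphenyl)methyl]-3,5-dihydroxy-4,4-dimethylcyclohexa-2,5-dien-1-one | CCCC(=O)c1c(O)cc(O)c(CC2=C(O)C(C)(C)C(O)=C(C(C)=O)C2=O)c1O | target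

## Step count and risks

Total step count: 7. Longest linear sequence: 5 steps (steps 1, 2, 3, 6, 7); the other branch is steps 4, 5, 6, 7.

The three steps most likely to fail:

**Step 6.** The free acetyl-dione of 8 may sequester palladium as an O,O-chelate, or the boron homoenolate may protodeboronate before it transmetalates. The fallback is to cross-couple before the dearomatisation. It sets out from 5 and uses bromide 4. C-alkylation of 5 with potassium (bromomethyl)trifluoroborate (K2CO3, acetone/H2O) gives the aromatic potassium [(3-acetyl-2,4,6-trihydroxyphenyl)methyl]trifluoroborate F1. Coupling of F1 with 4 (Pd(OAc)2, RuPhos, K2CO3, toluene/H2O, 85 °C) gives 1-[3-(3-acetyl-2,4,6-trihydroxybenzyl)-2,4,6-tris(benzyloxy)phenyl]butan-1-one F2. Geminal C-methylation of F2 (MeI, NaOMe, MeOH) at the only unsubstituted carbon of its free phloroglucinol ring then builds ring B and comes back to the route at 9.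

**Step 5.** O-alkylation or double alkylation may compete with C6-monoalkylation. The fallback makes the carbon–boron bond by conjugate borylation. It sets out from 7. A Mannich reaction (aqueous CH2O, Me2NH, EtOH, rt) gives 2-acetyl-6-[(dimethylamino)methyl]-3,5-dihydroxy-4,4-dimethylcyclohexa-2,5-dien-1-one F3. Warming F3 with B2pin2, CuCl (10 mol %), 4,5-bis(diphenylphosphino)-9,9-dimethylxanthene and catalytic K2CO3 in MeOH/THF at 50 °C replaces the amine by boron through elimination and copper-mediated boryl addition at the exocyclic carbon. This gives 2-acetyl-3,5-dihydroxy-4,4-dimethyl-6-[(4,4,5,5-tetramethyl-1,3,2-dioxaborolan-2-yl)methyl]cyclohexa-2,5-dien-1-one F4. KHF2 in aqueous MeOH converts F4 into the trifluoroborate and comes back to the route at 8.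

**Step 7.** The aryl ketone may be over-reduced, or hydrogenolysis may stall on the polar, chelating product. The fallback uses acid-labile protection. It sets out from 2. NaH and chloromethyl methyl ether in DMF give 1-[2,4,6-tris(methoxymethoxy)phenyl]butan-1-one F5. NBS in MeCN gives 1-[3-bromo-2,4,6-tris(methoxymethoxy)phenyl]butan-1-one F6. Coupling of F6 with 8 under the step 6 conditions gives 2-acetyl-6-{[3-butanoyl-2,4,6-tris(methoxymethoxy)phenyl]methyl}-3,5-dihydroxy-4,4-dimethylcyclohexa-2,5-dien-1-one F7. HCl (3 M) in MeOH at rt removes the three acetals and comes back to the route at 10.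

## Further compounds

F1 | step 6 | potassium [(3-acetyl-2,4,6-trihydroxyphenyl)methyl]trifluoroborate | CC(=O)c1c(O)cc(O)c(C[B-](F)(F)F)c1O.[K+]
F2 | step 6 | 1-[3-(3-acetyl-2,4,6-trihydroxybenzyl)-2,4,6-tris(benzyloxy)phenyl]butan-1-one | CCCC(=O)c1c(OCc2ccccc2)cc(OCc2ccccc2)c(Cc2c(O)cc(O)c(C(C)=O)c2O)c1OCc1ccccc1
F3 | step 5 | 2-acetyl-6-[(dimethylamino)methyl]-3,5-dihydroxy-4,4-dimethylcyclohexa-2,5-dien-1-one | CC(=O)C1=C(O)C(C)(C)C(O)=C(CN(C)C)C1=O
F4 | step 5 | 2-acetyl-3,5-dihydroxy-4,4-dimethyl-6-[(4,4,5,5-tetramethyl-1,3,2-dioxaborolan-2-yl)methyl]cyclohexa-2,5-dien-1-one | CC(=O)C1=C(O)C(C)(C)C(O)=C(CB2OC(C)(C)C(C)(C)O2)C1=O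
F5 | step 7 | 1-[2,4,6-tris(methoxymethoxy)phenyl]butan-1-one | CCCC(=O)c1c(OCOC)cc(OCOC)cc1OCOC
F6 | step 7 | 1-[3-bromo-2,4,6-tris(methoxymethoxy)phenyl]butan-1-one | CCCC(=O)c1c(OCOC)cc(OCOC)c(Br)c1OCOC
F7 | step 7 | 2-acetyl-6-{[3-butanoyl-2,4,6-tris(methoxymethoxy)phenyl]methyl}-3,5-dihydroxy-4,4-dimethylcyclohexa-2,5-dien-1-one | CCCC(=O)c1c(OCOC)cc(OCOC)c(CC2=C(O)C(C)(C)C(O)=C(C(C)=O)C2=O)c1OCOC
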